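**Retrosynthetic overview**

- Feature: ring A (the benzene) carries O1 on C8a, the C4 methylene on the neighbouring C4a and the carboxyl carbon on C6, para to O1. This is the pattern left when N1=N2 of a 3-alkoxypyridazine with an acceptor at C6 is replaced by the two carbons of an alkyne tethered through that oxygen. The only stereocentre, C2 (R), lies in the tether.
- Last disconnections: the acid from its methyl ester; the central bond of the E,E-diene by palladium-catalysed coupling of a chroman E-iodoalkene (from the C2 aldehyde) with the E-alkenylalane obtained by methylalumination of an alkyne made from dihydro-β-ionone, whose cyclohexene ring is bought.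
- Key disconnection: C4a–C8a and C5–C6, formed together in an intramolecular pyridazine–alkyne [4+2] cycloaddition with loss of N2, which closes ring A and ring B in one step.
- Precursor: the tertiary alkyl pyridazinyl ether from 6-chloropyridazine-3-carbonitrile and the alkynol made from trityl-protected (S)-2-methylglycidol and allenylmagnesium bromide; the glycidol supplies C2.

Key step: step 4

Remark: the C6 carboxyl carbon is carried through the cycloaddition as a nitrile, because a methyl ester on the chlorodiazine would be open to acyl exchange by the tertiary alkoxide of step 3 and the nitrile is the stronger acceptor; the primary oxygen is carried as a trityl ether, because a silyl ether there would migrate to the neighbouring tertiary alkoxide. Compounds 1, 3, 6 and 14 are taken as commercial.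

**Route**

Step 1
Reactants: 1 (S)-2-methylglycidol
Product: 2 (R)-2-methyl-2-[(trityloxy)methyl]oxirane
Conditions: TrCl (1.1 equiv), Et3N, DMAP (cat.), CH2Cl2, 0 °C → rt
Reagents that add atoms: trityl chloride, ClC(c1ccccc1)(c1ccccc1)c1ccccc1
Why: Tritylation of the primary hydroxyl (SN1-type etherification by the trityl cation with an amine base) leaves the epoxide and the quaternary stereocentre untouched, the descriptor changing from S to R only through the CIP ranking, and an ether is chosen because, unlike a silyl group, it cannot migrate onto the tertiary alkoxide generated in step 3.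

Step 2
Reactants: 2 (R)-2-methyl-2-[(trityloxy)methyl]oxirane; 3 propargyl bromide
Product: 5 (2R)-2-methyl-1-(trityloxy)hex-5-yn-2-ol, via allenylmagnesium bromide 4 (not isolated)
Conditions: 3, Mg, HgCl2 (cat.), Et2O, 0 °C; then 2, −78 → 0 °C; aq. NH4Cl
Reagents that add atoms: none
Why: Allenylmagnesium bromide attacks the unsubstituted epoxide carbon through its γ-carbon (SE2′ opening of an epoxide by a propargyl/allenyl Grignard reagent) to give the homopropargylic tertiary alcohol, and since no bond at the stereocentre is broken its configuration is retained.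

Step 3
Reactants: 5 (2R)-2-methyl-1-(trityloxy)hex-5-yn-2-ol; 6 6-chloropyridazine-3-carbonitrile
Product: 7 6-{[(2R)-2-methyl-1-(trityloxy)hex-5-yn-2-yl]oxy}pyridazine-3-carbonitrile
Conditions: KN(SiMe3)2 (1.05 equiv), THF, −78 °C; then 6 (1.2 equiv), −78 → 0 °C
Reagents that add atoms: none
Why: Nucleophilic aromatic substitution (addition–elimination) of the potassium tertiary alkoxide at the chlorine-bearing carbon, which is activated by both ring nitrogens and the para nitrile, should be clean because the nitrile offers the alkoxide no acyl-exchange pathway and the trityl ether cannot migrate, so only the tertiary oxygen is arylated.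

Step 4
Reactants: 7 6-{[(2R)-2-methyl-1-(trityloxy)hex-5-yn-2-yl]oxy}pyridazine-3-carbonitrile
Product: 9 (2R)-2-methyl-2-[(trityloxy)methyl]chromane-6-carbonitrile, via diazabicyclooctatriene cycloadduct 8 (not isolated)
Conditions: 1,2-dichlorobenzene (0.02 M), 2,6-di-tert-butyl-4-methylpyridine (0.2 equiv), argon, base-washed sealed tube, 155 °C
Reagents that add atoms: none
Why: The tethered alkyne (2π) adds across the oxygen-bearing and the nitrile-bearing carbons of the diazine (4π, LUMO lowered by the two nitrogens and the nitrile) in a concerted inverse-electron-demand [4+2] cycloaddition, and the 2,3-diazabicyclo[2.2.2]octatriene 8 loses N2 by retro-[4+2] to give the benzene directly. The closest known reaction type is the thermal intramolecular cycloaddition of 3-(alkynyloxy)pyridazines and of alkyne-tethered pyridazinecarbonitriles, which gives 2,3-dihydrobenzofurans and chromans with extrusion of N2. Ring B closes as the six-membered ring O1–C2–C3–C4–C4a–C8a through the new C4a–C8a bond, because the four-atom tether delivers the internal alkyne carbon to the oxygen-bearing diazine carbon; ring A is completed by the second new bond C5–C6 and becomes aromatic when N2 leaves. No stereocentre is formed in the product and no bond to C2 is broken, so the R configuration from the glycidol is carried through. The selectivity needed is chemoselectivity over retro-ene loss of the tertiary alkyl heteroaryl ether (to a pyridazinone and an alkene); that process has the higher activation energy, so the step is run at the lowest temperature that the nitrile-activated diazine and the fully substituted C2 (reactive-rotamer effect) allow, with a hindered pyridine keeping the medium acid-free. Regiochemistry needs no control, since the tether length fixes it and places the nitrile carbon on C6, para to O1.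

Step 5
Reactants: 9 (2R)-2-methyl-2-[(trityloxy)methyl]chromane-6-carbonitrile
Product: 11 methyl (2R)-2-(hydroxymethyl)-2-methylchromane-6-carboxylate, via imidate hydrochloride 10 (not isolated)
Conditions: anhydrous HCl (sat.), MeOH/CH2Cl2, 0 °C → rt; then H2O, rt
Reagents that add atoms: methanol, CO; water, O
Why: In a Pinner reaction HCl-promoted addition of methanol to the aryl nitrile should give the imidate hydrochloride, which water hydrolyses to the methyl ester, while the same acid solvolyses the trityl ether to the primary alcohol, and the C2–O1 bond, flanked by an electron-withdrawing CH2O group, should not ionise under these cold conditions, so C2 keeps its configuration.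

Step 6
Reactants: 11 methyl (2R)-2-(hydroxymethyl)-2-methylchromane-6-carboxylate
Product: 12 methyl (2R)-2-formyl-2-methylchromane-6-carboxylate
Conditions: Dess–Martin periodinane, pyridine, CH2Cl2, 0 °C → rt
Reagents that add atoms: none
Why: Dess–Martin oxidation of the neopentyl-type primary alcohol stops at the aldehyde, which cannot epimerise because its α-carbon (C2) is fully substituted.

Step 7
Reactants: 12 methyl (2R)-2-formyl-2-methylchromane-6-carboxylate
Product: 13 methyl (2R)-2-[(E)-2-iodoethenyl]-2-methylchromane-6-carboxylate
Conditions: CrCl2 (8 equiv), CHI3 (3 equiv), THF/1,4-dioxane, 0 °C → rt, dark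
Reagents that add atoms: iodoform, IC(I)I
Why: In the Takai olefination the geminal dichromium species formed from CHI3 and divalent chromium adds to the aldehyde and eliminates to the E-iodoalkene, the E preference being strongest for α-branched aldehydes, and the aryl ester is inert to CrCl2.

Step 8
Reactants: 14 dihydro-β-ionone
Product: 16 2-(but-3-yn-1-yl)-1,3,3-trimethylcyclohex-1-ene, via enol diethyl phosphate 15 (not isolated)
Conditions: LiN(i-Pr)2 (1.05 equiv), THF, −78 °C; ClP(O)(OEt)2, −78 °C → rt; then LiN(i-Pr)2 (2.3 equiv), −78 °C → rt; H2O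
Reagents that add atoms: none
Why: Kinetic deprotonation at the methyl group, O-phosphorylation and base-induced β-elimination of diethyl phosphate from the terminal enol phosphate (the enol phosphate route from a methyl ketone to a terminal alkyne) should give the alkyne, which is held as its acetylide until the quench and so does not isomerise, while the tetrasubstituted ring alkene is inert.

Step 9
Reactants: 16 2-(but-3-yn-1-yl)-1,3,3-trimethylcyclohex-1-ene; 13 methyl (2R)-2-[(E)-2-iodoethenyl]-2-methylchromane-6-carboxylate
Product: 18 methyl (2R)-2-methyl-2-[(1E,3E)-4-methyl-6-(2,6,6-trimethylcyclohex-1-en-1-yl)hexa-1,3-dien-1-yl]chromane-6-carboxylate, via E-alkenyldimethylalane 17 (not isolated)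
Conditions: 16 (1.5 equiv), AlMe3 (3 equiv), Cp2ZrCl2 (0.3 equiv), CH2Cl2, 0 °C → rt; volatiles removed in vacuo; then 13, Pd(PPh3)4 (5 mol %), ZnCl2 (0.3 equiv), THF, rt
Reagents that add atoms: trimethylaluminium, C[Al](C)C
Why: Zirconocene-catalysed syn methylalumination of the terminal alkyne (Negishi carboalumination) places methyl on the internal and aluminium on the terminal carbon with E geometry, and the alkenylalane then couples with retention at both partners with the E-iodoalkene under zerovalent palladium and ZnCl2 co-catalysis (Negishi coupling), which fixes both diene double bonds as E, while removal of excess AlMe3 beforehand spares the ester and limits methyl transfer.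

Step 10
Reactants: 18 methyl (2R)-2-methyl-2-[(1E,3E)-4-methyl-6-(2,6,6-trimethylcyclohex-1-en-1-yl)hexa-1,3-dien-1-yl]chromane-6-carboxylate
Product: 19 (2R)-2-methyl-2-[(1E,3E)-4-methyl-6-(2,6,6-trimethylcyclohex-1-en-1-yl)hexa-1,3-dien-1-yl]chromane-6-carboxylic acid (target, CNP0265961.1)
Conditions: LiOH·H2O (5 equiv), THF/MeOH/H2O, rt → 40 °C; then 0.5 M aq. HCl to pH 4–5, 0 °C
Reagents that add atoms: lithium hydroxide, [Li+].[OH-]
Why: Saponification (BAc2) of the aryl methyl ester by hydroxide leaves the diene, the tetrasubstituted alkene and the tertiary allylic aryl ether untouched, and acidification only to pH 4–5 in the cold avoids ionisation at C2.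

**Compound list**

1 | (S)-2-methylglycidol | OC[C@@]1(C)CO1 | starting material
2 | (R)-2-methyl-2-[(trityloxy)methyl]oxirane | C(c1ccccc1)(c1ccccc1)(c1ccccc1)OC[C@@]2(C)CO2 | intermediate
3 | propargyl bromide | C#CCBr | starting material
4 | allenylmagnesium bromide (not isolated) | C=C=C[Mg]Br | intermediate
5 | (2R)-2-methyl-1-(trityloxy)hex-5-yn-2-ol | C(c1ccccc1)(c1ccccc1)(c1ccccc1)OC[C@@](C)(CCC#C)O | intermediate
6 | 6-chloropyridazine-3-carbonitrile | N#Cc1ccc(Cl)nn1 | starting material
7 | 6-{[(2R)-2-methyl-1-(trityloxy)hex-5-yn-2-yl]oxy}pyridazine-3-carbonitrile | C(c1ccccc1)(c1ccccc1)(c1ccccc1)OC[C@@](C)(CCC#C)Oc2ccc(C#N)nn2 | intermediate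
8 | 2,3-diazabicyclo[2.2.2]octatriene cycloadduct of 7 (not isolated; either bridgehead diastereomer, both give 9) | N#CC12N=NC3(O[C@@](C)(COC(c4ccccc4)(c4ccccc4)c4ccccc4)CCC3=C1)C=C2 | intermediate
9 | (2R)-2-methyl-2-[(trityloxy)methyl]chromane-6-carbonitrile | C(c1ccccc1)(c1ccccc1)(c1ccccc1)OC[C@@]2(C)CCc3cc(C#N)ccc3O2 | intermediate
10 | methyl (2R)-2-(hydroxymethyl)-2-methylchromane-6-carboximidate hydrochloride (not isolated) | OC[C@@]1(C)CCc2cc(C(=N)OC)ccc2O1.Cl | intermediate
11 | methyl (2R)-2-(hydroxymethyl)-2-methylchromane-6-carboxylate | OC[C@@]1(C)CCc2cc(C(=O)OC)ccc2O1 | intermediate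
12 | methyl (2R)-2-formyl-2-methylchromane-6-carboxylate | O=C[C@@]1(C)CCc2cc(C(=O)OC)ccc2O1 | intermediate
13 | methyl (2R)-2-[(E)-2-iodoethenyl]-2-methylchromane-6-carboxylate | I/C=C/[C@@]1(C)CCc2cc(C(=O)OC)ccc2O1 | intermediate
14 | dihydro-β-ionone, 4-(2,6,6-trimethylcyclohex-1-en-1-yl)butan-2-one | CC(=O)CCC1=C(C)CCCC1(C)C | starting material
15 | diethyl 4-(2,6,6-trimethylcyclohex-1-en-1-yl)but-1-en-2-yl phosphate (not isolated) | C=C(CCC1=C(C)CCCC1(C)C)OP(=O)(OCC)OCC | intermediate
16 | 2-(but-3-yn-1-yl)-1,3,3-trimethylcyclohex-1-ene | C#CCCC1=C(C)CCCC1(C)C | intermediate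
17 | dimethyl[(1E)-2-methyl-4-(2,6,6-trimethylcyclohex-1-en-1-yl)but-1-en-1-yl]alumane (not isolated) | C[Al](C)/C=C(\C)CCC1=C(C)CCCC1(C)C | intermediate
18 | methyl (2R)-2-methyl-2-[(1E,3E)-4-methyl-6-(2,6,6-trimethylcyclohex-1-en-1-yl)hexa-1,3-dien-1-yl]chromane-6-carboxylate | CC1=C(CC/C(C)=C/C=C/[C@@]2(C)CCc3cc(C(=O)OC)ccc3O2)C(C)(C)CCC1 | intermediate
19 | (2R)-2-methyl-2-[(1E,3E)-4-methyl-6-(2,6,6-trimethylcyclohex-1-en-1-yl)hexa-1,3-dien-1-yl]chromane-6-carboxylic acid | CC1=C(CC/C(C)=C/C=C/[C@@]2(C)CCc3cc(C(=O)O)ccc3O2)C(C)(C)CCC1 | target

**Step count**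

Total: 10 steps. Longest linear sequence: 9 steps (steps 1–7, 9 and 10); step 8 is the side branch.

**Steps most likely to fail, with fallbacks**

1. Step 4. Retro-ene loss (or trace-acid ionisation) of the tertiary alkyl heteroaryl ether may outrun the cycloaddition, which for a six-membered ring B needs more heat than the five-membered analogues. Fallback, from 2 back to 9, with ring A bought and only ring B closed: epoxide 2 is homologated with dimethylsulfonium methylide (Me3S+ I−, n-BuLi, THF, −10 °C → rt) to (2R)-2-methyl-1-(trityloxy)but-3-en-2-ol F1. Heck arylation of F1 with 3-bromo-4-fluorobenzonitrile (Pd(OAc)2, P(o-tol)3, Et3N, MeCN, 80 °C) should give 4-fluoro-3-[(1E,3R)-3-hydroxy-3-methyl-4-(trityloxy)but-1-en-1-yl]benzonitrile F2. Diimide reduction (TsNHNH2, NaOAc, THF/H2O, reflux) saturates the alkene to 4-fluoro-3-[(3R)-3-hydroxy-3-methyl-4-(trityloxy)butyl]benzonitrile F3. KN(SiMe3)2 in THF/DMF then closes ring B by intramolecular SNAr of the tertiary alkoxide on the fluoride para to the nitrile, giving 9.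

2. Step 9. Methyl transfer from aluminium to the iodoalkene, incomplete regiocontrol in the methylalumination, or ionisation of the allylic aryl ether at C2 by zerovalent palladium may erode the coupling. Fallback, from 16 back to 18, without palladium: the same methylalumination of 16 is quenched with I2 (THF, −30 °C) to give 2-[(3E)-4-iodo-3-methylbut-3-en-1-yl]-1,3,3-trimethylcyclohex-1-ene F6. Iodine–lithium exchange (t-BuLi, Et2O, −78 °C) and stannylation with Bu3SnCl give tributyl[(1E)-2-methyl-4-(2,6,6-trimethylcyclohex-1-en-1-yl)but-1-en-1-yl]stannane F7. F7 is then coupled with iodoalkene 13 by monovalent copper, Cu(O2C-2-C4H3S) (1.5 equiv), in NMP at 0 °C → rt (copper-mediated Stille-type coupling), with retention of both alkene geometries, to give 18.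

3. Step 5. The alcoholysis of the electron-rich aryl nitrile may stall or divert to the primary amide, or prolonged strong acid may begin to open the tertiary ether at C2. Fallback, from 9 back to 11, with the nitrile hydrolysed under base instead: mild detritylation (TsOH·H2O cat., MeOH/CH2Cl2, rt) gives (2R)-2-(hydroxymethyl)-2-methylchromane-6-carbonitrile F4. Alkaline hydrolysis (KOH, ethylene glycol/H2O, 130 °C; then acidification) gives (2R)-2-(hydroxymethyl)-2-methylchromane-6-carboxylic acid F5. Carboxylate alkylation (MeI, K2CO3, DMF, rt) then gives 11.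

**Further compounds**

F1 | step 4 | (2R)-2-methyl-1-(trityloxy)but-3-en-2-ol | C(c1ccccc1)(c1ccccc1)(c1ccccc1)OC[C@@](C)(C=C)O
F2 | step 4 | 4-fluoro-3-[(1E,3R)-3-hydroxy-3-methyl-4-(trityloxy)but-1-en-1-yl]benzonitrile | C(c1ccccc1)(c1ccccc1)(c1ccccc1)OC[C@@](C)(/C=C/c2cc(C#N)ccc2F)O
F3 | step 4 | 4-fluoro-3-[(3R)-3-hydroxy-3-methyl-4-(trityloxy)butyl]benzonitrile | C(c1ccccc1)(c1ccccc1)(c1ccccc1)OC[C@@](C)(CCc2cc(C#N)ccc2F)O
F4 | step 5 | (2R)-2-(hydroxymethyl)-2-methylchromane-6-carbonitrile | OC[C@@]1(C)CCc2cc(C#N)ccc2O1
F5 | step 5 | (2R)-2-(hydroxymethyl)-2-methylchromane-6-carboxylic acid | OC[C@@]1(C)CCc2cc(C(=O)O)ccc2O1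
F6 | step 9 | 2-[(3E)-4-iodo-3-methylbut-3-en-1-yl]-1,3,3-trimethylcyclohex-1-ene | CC1=C(CC/C(C)=C/I)C(C)(C)CCC1
F7 | step 9 | tributyl[(1E)-2-methyl-4-(2,6,6-trimethylcyclohex-1-en-1-yl)but-1-en-1-yl]stannane | CC1=C(CC/C(C)=C/[Sn](CCCC)(CCCC)CCCC)C(C)(C)CCC1
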